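**Strategy.** The route rests on disconnecting the O1–C2 bond of the dihydrofuran ring (O1, C2, C3, C3a, C7a) of the furo[3,2-c]pyran-4-one core. C2 carries both O1 and the catechol ring, whose 4-oxygen is para to C2, so this bond is the 1,6-addition of the pyranone enol oxygen to a para-quinone methide. Such a species can be released from a donor–acceptor spirocyclopropane: a trans-1-aryl-2-pyranonyl cyclopropane spiro-fused at the future C3a to 6-methylpyran-2,4-dione, with the catechol masked as electron-poor acetates. Acetate removal opens the C2–C3a bond and recloses through oxygen, giving the trans-dihydrofuran in one operation, with C3 carried unchanged from an enantioselective cyclopropanation.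

Key step: step 7

Remarks on the chemistry:
- Rh2(NTTL)4 is defined as the catalyst enantiomer that gives the (1S,2R) cyclopropane.
- Assumption: the spiro carbon of the cyclopropane is drawn 3R; it becomes sp2 in the key step, so its 3S epimer is carried forward equally.
- Stereochemical check: the target is (2S,3S), which is the trans isomer. The cyclopropane carbon that becomes C3 is labelled R before and S after the key step although it is not touched, because ring opening changes the CIP ranking of its neighbours.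
- The catechol acetates are kept; the carbonate is used substoichiometrically in a THF-rich, degassed medium at 0 °C so that acetate cleavage outruns attack on the spiro enol lactone.

**Route**

Step 1
Reactants: 1 4-hydroxy-6-methyl-2H-pyran-2-one
Product: 2 4-(methoxymethoxy)-6-methyl-2H-pyran-2-one
Conditions: MOMCl, iPr2NEt, CH2Cl2, 0 °C → rt
Reagents that add atoms: chloromethyl methyl ether, COCCl
Why: Williamson-type O-alkylation of the acidic 4-hydroxyl (a vinylogous carboxylic acid) with the hard electrophile MOMCl under Hünig's base should give the 4-alkoxy-2-pyranone and remove the O–H bond that would interfere with the later dienolate and carbenoid steps.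

Step 2
Reactants: 3 3,4-dihydroxybenzaldehyde
Product: 4 3,4-bis[(tert-butyldimethylsilyl)oxy]benzaldehyde
Conditions: TBSCl, imidazole, DMF, rt
Reagents that add atoms: tert-butyldimethylsilyl chloride, CC(C)(C)[Si](C)(C)Cl
Why: Corey silylation of both phenols should give an aldehyde without acidic protons or electrophilic esters, so that it tolerates the lithium dienolate of step 3.

Step 3
Reactants: 2 4-(methoxymethoxy)-6-methyl-2H-pyran-2-one; 4 3,4-bis[(tert-butyldimethylsilyl)oxy]benzaldehyde
Product: 8 6-[(E)-2-{3,4-bis[(tert-butyldimethylsilyl)oxy]phenyl}ethenyl]-4-(methoxymethoxy)-2H-pyran-2-one, via lithium dienolate 5 (not isolated), via lithium aldolate 6 (not isolated), via benzylic mesylate 7 (not isolated)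
Conditions: LiN(SiMe3)2, THF, −78 °C; 4; MsCl, −78 → 0 °C; Et3N, 0 °C → rt
Reagents that add atoms: none
Why: Vinylogous aldol addition followed by elimination: the amide base removes a proton of the C6 methyl group, the extended dienolate attacks the aldehyde through its exocyclic carbon, and the mesylated aldolate should eliminate with triethylamine to the fully conjugated, thermodynamically preferred E-alkene.

Step 4
Reactants: 8 6-[(E)-2-{3,4-bis[(tert-butyldimethylsilyl)oxy]phenyl}ethenyl]-4-(methoxymethoxy)-2H-pyran-2-one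
Product: 10 4-{(E)-2-[4-(methoxymethoxy)-2-oxo-2H-pyran-6-yl]ethenyl}-1,2-phenylene diacetate, via free catechol 9 (not isolated)
Conditions: Bu4NF, AcOH, THF, 0 °C; then Ac2O, pyridine, DMAP (cat.), 0 °C → rt
Reagents that add atoms: acetic anhydride, CC(=O)OC(C)=O
Why: Buffered fluoride desilylation followed by acetylation in the same flask should exchange the electron-releasing silyl ethers for electron-poor acetates, which make the aryl ring too weak a donor to open the cyclopropane of step 6 and are removable later by mild base, while the MOM enol ether is inert to both reagents.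

Step 5
Reactants: 1 4-hydroxy-6-methyl-2H-pyran-2-one
Product: 11 3-diazo-6-methyl-2H-pyran-2,4(3H)-dione
Conditions: 4-acetamidobenzenesulfonyl azide, Et3N, MeCN, 0 °C → rt
Reagents that add atoms: 4-acetamidobenzenesulfonyl azide, CC(=O)Nc1ccc(cc1)S(=O)(=O)N=[N+]=[N-]
Why: Regitz diazo transfer to the doubly activated C3 position of the cyclic 1,3-dicarbonyl tautomer should proceed under mild amine base and give a stable acceptor/acceptor diazo compound.

Step 6
Reactants: 10 4-{(E)-2-[4-(methoxymethoxy)-2-oxo-2H-pyran-6-yl]ethenyl}-1,2-phenylene diacetate; 11 3-diazo-6-methyl-2H-pyran-2,4(3H)-dione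
Product: 12 4-{(1S,2R,3R)-2-[4-(methoxymethoxy)-2-oxo-2H-pyran-6-yl]-6-methyl-4,8-dioxo-5-oxaspiro[2.5]oct-6-en-1-yl}-1,2-phenylene diacetate (aryl and pyranonyl trans)
Conditions: Rh2(NTTL)4 (2 mol %; ligand enantiomer chosen for the configuration of 12), 11 (2 equiv, slow addition), 4 Å MS, toluene, 40 °C
Reagents that add atoms: none
Why: Rhodium-carbenoid cyclopropanation: the electrophilic carbenoid of divalent rhodium formed from 11 adds to the styryl C=C bond in a concerted, stereospecific [2+1] manner, so the E geometry becomes the trans relationship of aryl and pyranonyl groups, while the chiral N-naphthaloyl-tert-leucinate ligands choose the alkene face and so set C1 (S) and C2 (R) together; the acetates keep the aryl ring too weak a donor for ring opening by the Lewis acidic catalyst, and the spiro carbon (either epimer) is erased in step 7.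

Step 7
Reactants: 12 4-{(1S,2R,3R)-2-[4-(methoxymethoxy)-2-oxo-2H-pyran-6-yl]-6-methyl-4,8-dioxo-5-oxaspiro[2.5]oct-6-en-1-yl}-1,2-phenylene diacetate
Product: 15 (2S,3S)-2-(3,4-dihydroxyphenyl)-3-[4-(methoxymethoxy)-2-oxo-2H-pyran-6-yl]-6-methyl-2,3-dihydro-4H-furo[3,2-c]pyran-4-one, via catechol spirocyclopropane 13 (not isolated), via para-quinone methide 14 (not isolated)
Conditions: K2CO3 (0.5 equiv), MeOH–THF (1:3, degassed), Ar, 0 °C; AcOH quench
Reagents that add atoms: none
Why: Proposed new method: methanolysis of the catechol acetates gives the 4-phenoxide, para to the benzylic cyclopropane carbon, whose electron push should cleave the C1–C3 cyclopropane bond (the future C2–C3a) heterolytically to a para-quinone methide paired with the pyran-2,4-dione enolate, and the enolate oxygen then adds to the methide carbon in an oxa-1,6-addition that restores the arene and forms O1–C2. The closest known reaction type is the Cloke–Wilson rearrangement of donor–acceptor cyclopropyl ketones to 2,3-dihydrofurans under Lewis acid or nucleophile catalysis; only the trigger, a phenoxide unmasked in the flask, is new. The dihydrofuran ring closes in a 5-exo-trig mode, the attacked C=C bond of the quinone methide being exocyclic to the new ring. C3 is the former cyclopropane C2 and is not touched, while the new C2 centre is set under thermodynamic control, since the phenoxide can reopen O1–C2, so the aryl group should settle anti to the C3 pyranonyl group (2S,3S) and both spiro epimers converge. The step needs oxygen rather than carbon reclosure and closure through the ketone-derived rather than the lactone oxygen, both secured by reversibility in favour of the strain-free 4-alkoxy-2-pyranone; it also needs acetate cleavage to outrun attack on the spiro enol lactone, secured by the high acyl-transfer reactivity of catechol acetates at 0 °C with substoichiometric carbonate.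

Step 8
Reactants: 15 (2S,3S)-2-(3,4-dihydroxyphenyl)-3-[4-(methoxymethoxy)-2-oxo-2H-pyran-6-yl]-6-methyl-2,3-dihydro-4H-furo[3,2-c]pyran-4-one
Product: 16 (2S,3S)-2-[3,4-bis(methoxymethoxy)phenyl]-3-[4-(methoxymethoxy)-2-oxo-2H-pyran-6-yl]-6-methyl-2,3-dihydro-4H-furo[3,2-c]pyran-4-one
Conditions: MOMCl, iPr2NEt, CH2Cl2, 0 °C → rt
Reagents that add atoms: chloromethyl methyl ether, COCCl
Why: Williamson-type alkylation of both phenols caps the acidic catechol protons and, by removing the phenoxide donor, should shut off reopening of the O1–C2 bond under the basic conditions of step 10.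

Step 9
Reactants: 17 4-hydroxybenzaldehyde
Product: 18 4-(methoxymethoxy)benzaldehyde
Conditions: MOMCl, iPr2NEt, CH2Cl2, 0 °C → rt
Reagents that add atoms: chloromethyl methyl ether, COCCl
Why: Williamson-type acetal ether formation protects the phenol so that the aldehyde brings no acidic proton into the aldol step and is unmasked with the other MOM groups at the end.

Step 10
Reactants: 16 (2S,3S)-2-[3,4-bis(methoxymethoxy)phenyl]-3-[4-(methoxymethoxy)-2-oxo-2H-pyran-6-yl]-6-methyl-2,3-dihydro-4H-furo[3,2-c]pyran-4-one; 18 4-(methoxymethoxy)benzaldehyde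
Product: 22 (2S,3S)-2-[3,4-bis(methoxymethoxy)phenyl]-3-[4-(methoxymethoxy)-2-oxo-2H-pyran-6-yl]-6-{(E)-2-[4-(methoxymethoxy)phenyl]ethenyl}-2,3-dihydro-4H-furo[3,2-c]pyran-4-one, via lithium dienolate 19 (not isolated), via lithium aldolate 20 (not isolated), via benzylic mesylate 21 (not isolated)
Conditions: LiN(SiMe3)2 (1.05 equiv), THF, −78 °C; 18; MsCl, −78 °C; Et3N, −78 → 0 °C
Reagents that add atoms: none
Why: Vinylogous aldol addition followed by mesylate elimination: the bulky amide should remove a proton from the unhindered C6 methyl group under kinetic control at −78 °C (the C3–H is tertiary and flanked by the aryl-bearing C2 and two rings, and loss of O1 from a C3 anion would be a stereoelectronically disfavoured retro-5-endo-trig process), the dienolate adds through its exocyclic carbon to the non-enolisable aldehyde, and the para-alkoxybenzylic mesylate eliminates with triethylamine to the conjugated E-alkene without touching C2 or C3.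

Step 11
Reactants: 22 (2S,3S)-2-[3,4-bis(methoxymethoxy)phenyl]-3-[4-(methoxymethoxy)-2-oxo-2H-pyran-6-yl]-6-{(E)-2-[4-(methoxymethoxy)phenyl]ethenyl}-2,3-dihydro-4H-furo[3,2-c]pyran-4-one
Product: 23 (2S,3S)-2-(3,4-dihydroxyphenyl)-3-(4-hydroxy-2-oxo-2H-pyran-6-yl)-6-[(E)-2-(4-hydroxyphenyl)ethenyl]-2,3-dihydro-4H-furo[3,2-c]pyran-4-one
Conditions: HCl (3 M in MeOH), THF, Ar, 0 °C → rt
Reagents that add atoms: none
Why: Acid-catalysed acetal exchange with methanol should remove all four MOM groups as dimethoxymethane, which keeps formaldehyde away from the nucleophilic pyranone C3 position, at a temperature that leaves the lactones, the styryl double bond and the trans-dihydrofuran intact.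

**Compound list**

1 | 4-hydroxy-6-methyl-2H-pyran-2-one | Cc1cc(O)cc(=O)o1 | starting material
2 | 4-(methoxymethoxy)-6-methyl-2H-pyran-2-one | Cc1cc(OCOC)cc(=O)o1 | intermediate
3 | 3,4-dihydroxybenzaldehyde | O=Cc1ccc(O)c(O)c1 | starting material
4 | 3,4-bis[(tert-butyldimethylsilyl)oxy]benzaldehyde | O=Cc1ccc(O[Si](C)(C)C(C)(C)C)c(O[Si](C)(C)C(C)(C)C)c1 | intermediate
5 | lithium 4-(methoxymethoxy)-6-methylidene-6H-pyran-2-olate (extended dienolate of 2, formed in the flask) | [Li+].[O-]C1=CC(OCOC)=CC(=C)O1 | intermediate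
6 | lithium 1-{3,4-bis[(tert-butyldimethylsilyl)oxy]phenyl}-2-[4-(methoxymethoxy)-2-oxo-2H-pyran-6-yl]ethan-1-olate (racemic, formed in the flask) | [Li+].[O-]C(Cc1cc(OCOC)cc(=O)o1)c1ccc(O[Si](C)(C)C(C)(C)C)c(O[Si](C)(C)C(C)(C)C)c1 | intermediate
7 | 1-{3,4-bis[(tert-butyldimethylsilyl)oxy]phenyl}-2-[4-(methoxymethoxy)-2-oxo-2H-pyran-6-yl]ethyl methanesulfonate (racemic, formed in the flask) | CS(=O)(=O)OC(Cc1cc(OCOC)cc(=O)o1)c1ccc(O[Si](C)(C)C(C)(C)C)c(O[Si](C)(C)C(C)(C)C)c1 | intermediate
8 | 6-[(E)-2-{3,4-bis[(tert-butyldimethylsilyl)oxy]phenyl}ethenyl]-4-(methoxymethoxy)-2H-pyran-2-one | O=c1cc(OCOC)cc(/C=C/c2ccc(O[Si](C)(C)C(C)(C)C)c(O[Si](C)(C)C(C)(C)C)c2)o1 | intermediate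
9 | 6-[(E)-2-(3,4-dihydroxyphenyl)ethenyl]-4-(methoxymethoxy)-2H-pyran-2-one (formed in the flask) | O=c1cc(OCOC)cc(/C=C/c2ccc(O)c(O)c2)o1 | intermediate
10 | 4-{(E)-2-[4-(methoxymethoxy)-2-oxo-2H-pyran-6-yl]ethenyl}-1,2-phenylene diacetate | O=c1cc(OCOC)cc(/C=C/c2ccc(OC(C)=O)c(OC(C)=O)c2)o1 | intermediate
11 | 3-diazo-6-methyl-2H-pyran-2,4(3H)-dione | CC1=CC(=O)C(=[N+]=[N-])C(=O)O1 | intermediate
12 | 4-{(1S,2R,3R)-2-[4-(methoxymethoxy)-2-oxo-2H-pyran-6-yl]-6-methyl-4,8-dioxo-5-oxaspiro[2.5]oct-6-en-1-yl}-1,2-phenylene diacetate (trans cyclopropane, key-step precursor) | O=c1cc(OCOC)cc([C@@H]2[C@@H](c3ccc(OC(C)=O)c(OC(C)=O)c3)[C@]24C(=O)C=C(C)OC4=O)o1 | intermediate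
13 | (1S,2R,3R)-1-(3,4-dihydroxyphenyl)-2-[4-(methoxymethoxy)-2-oxo-2H-pyran-6-yl]-6-methyl-5-oxaspiro[2.5]oct-6-ene-4,8-dione (present as its 4-phenoxide, formed in the flask) | O=c1cc(OCOC)cc([C@@H]2[C@@H](c3ccc(O)c(O)c3)[C@]24C(=O)C=C(C)OC4=O)o1 | intermediate
14 | 4-hydroxy-3-{(1R)-2-(3-hydroxy-4-oxocyclohexa-2,5-dien-1-ylidene)-1-[4-(methoxymethoxy)-2-oxo-2H-pyran-6-yl]ethyl}-6-methyl-2H-pyran-2-one (para-quinone methide, present as its pyranolate, methide geometry not defined, formed in the flask) | O=c1cc(OCOC)cc([C@H](C=C2C=CC(=O)C(O)=C2)c2c(O)cc(C)oc2=O)o1 | intermediate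
15 | (2S,3S)-2-(3,4-dihydroxyphenyl)-3-[4-(methoxymethoxy)-2-oxo-2H-pyran-6-yl]-6-methyl-2,3-dihydro-4H-furo[3,2-c]pyran-4-one (trans, key-step product) | O=c1cc(OCOC)cc([C@H]2c3c(cc(C)oc3=O)O[C@@H]2c2ccc(O)c(O)c2)o1 | intermediate
16 | (2S,3S)-2-[3,4-bis(methoxymethoxy)phenyl]-3-[4-(methoxymethoxy)-2-oxo-2H-pyran-6-yl]-6-methyl-2,3-dihydro-4H-furo[3,2-c]pyran-4-one | O=c1cc(OCOC)cc([C@H]2c3c(cc(C)oc3=O)O[C@@H]2c2ccc(OCOC)c(OCOC)c2)o1 | intermediate
17 | 4-hydroxybenzaldehyde | O=Cc1ccc(O)cc1 | starting material
18 | 4-(methoxymethoxy)benzaldehyde | O=Cc1ccc(OCOC)cc1 | intermediate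
19 | lithium (2S,3S)-2-[3,4-bis(methoxymethoxy)phenyl]-3-[4-(methoxymethoxy)-2-oxo-2H-pyran-6-yl]-6-methylidene-3,6-dihydro-2H-furo[3,2-c]pyran-4-olate (extended dienolate of 16, formed in the flask) | O=c1cc(OCOC)cc([C@H]2C3=C([O-])OC(=C)C=C3O[C@@H]2c2ccc(OCOC)c(OCOC)c2)o1.[Li+] | intermediate
20 | lithium aldolate of 16 and 18, 6-{2-(lithiooxy)-2-[4-(methoxymethoxy)phenyl]ethyl} derivative of 16 (both carbinol epimers, formed in the flask) | O=c1cc(OCOC)cc([C@H]2c3c(cc(CC([O-])c4ccc(OCOC)cc4)oc3=O)O[C@@H]2c2ccc(OCOC)c(OCOC)c2)o1.[Li+] | intermediate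
21 | methanesulfonate of the aldol adduct, 6-{2-(mesyloxy)-2-[4-(methoxymethoxy)phenyl]ethyl} derivative of 16 (both epimers, formed in the flask) | O=c1cc(OCOC)cc([C@H]2c3c(cc(CC(OS(C)(=O)=O)c4ccc(OCOC)cc4)oc3=O)O[C@@H]2c2ccc(OCOC)c(OCOC)c2)o1 | intermediate
22 | (2S,3S)-2-[3,4-bis(methoxymethoxy)phenyl]-3-[4-(methoxymethoxy)-2-oxo-2H-pyran-6-yl]-6-{(E)-2-[4-(methoxymethoxy)phenyl]ethenyl}-2,3-dihydro-4H-furo[3,2-c]pyran-4-one | O=c1cc(OCOC)cc([C@H]2c3c(cc(/C=C/c4ccc(OCOC)cc4)oc3=O)O[C@@H]2c2ccc(OCOC)c(OCOC)c2)o1 | intermediate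
23 | (2S,3S)-2-(3,4-dihydroxyphenyl)-3-(4-hydroxy-2-oxo-2H-pyran-6-yl)-6-[(E)-2-(4-hydroxyphenyl)ethenyl]-2,3-dihydro-4H-furo[3,2-c]pyran-4-one (CNP0330607.1) | O=c1cc(O)cc([C@H]2c3c(cc(/C=C/c4ccc(O)cc4)oc3=O)O[C@@H]2c2ccc(O)c(O)c2)o1 | target

**Step count.** Total: 11 steps. Longest linear sequence: 8 steps (1, 3, 4, 6, 7, 8, 10, 11).

**Steps most likely to fail**

1. Step 7 (Proposed new method). Methoxide may add to the enol-lactone carbonyl of the spiro ring, or open the activated cyclopropane at the benzylic carbon, before the acetates are cleaved. The transient quinone methide may also tautomerise to a vinylphenol, which would erase C3. The fallback sets out from 12 and uses the known Lewis acid-catalysed Cloke–Wilson rearrangement. Sc(OTf)3 (10 mol %) with 4 Å MS in 1,2-dichloroethane at 40 °C should ionise the C1–C3 bond and reclose through the ketone oxygen under thermodynamic control, giving 4-{(2S,3S)-3-[4-(methoxymethoxy)-2-oxo-2H-pyran-6-yl]-6-methyl-4-oxo-2,3-dihydro-4H-furo[3,2-c]pyran-2-yl}-1,2-phenylene diacetate F1 with C3 untouched. Both electrophilic sites of the spiro ring are then gone, and brief K2CO3/MeOH at 0 °C removes the acetates (and corrects any cis isomer through reversible phenoxide opening). The fallback comes back to the route at 15.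

2. Step 6. Carbene transfer to the 1,2-disubstituted, conjugated alkene may be slower than carbenoid decomposition or attack on the pyranone enol ether, and facial discrimination may be poor. Premature ring expansion by the Lewis acidic catalyst would only anticipate step 7. The fallback sets out from 1 and 10. PhI(OAc)2 with Na2CO3 converts 1 into the iodonium ylide 6-methyl-2-oxo-3-(phenyliodonio)-2H-pyran-4-olate F2. This transfers the same carbene to 10 at or below room temperature with the robust achiral catalyst Rh2(esp)2 in CH2Cl2, giving the racemic trans-spirocyclopropane F3. Preparative chromatography on a chiral stationary phase then supplies the (1S,2R) enantiomer, so enantiopurity comes from resolution instead of asymmetric induction. The fallback comes back to the route at 12.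

3. Step 10. Deprotonation may occur at C3 instead of the methyl group, leading to epimerisation or loss of O1, and proton transfer between substrate molecules may erode the kinetic selectivity. The fallback moves the carbon–carbon bond formation to the start, so that no strong base is used after the key step; it sets out from 1 and 18.
   - The dianion of 1 (LiN(iPr)2, 2.2 equiv, THF, −78 → 0 °C) adds through its methyl carbon to 18, giving racemic 4-hydroxy-6-{2-hydroxy-2-[4-(methoxymethoxy)phenyl]ethyl}-2H-pyran-2-one F4.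
   - Silylation (TBSOTf, 2,6-lutidine; the labile 4-O-silyl group is lost on aqueous work-up) gives 6-{2-[(tert-butyldimethylsilyl)oxy]-2-[4-(methoxymethoxy)phenyl]ethyl}-4-hydroxy-2H-pyran-2-one F5.
   - Diazo transfer as in step 5 gives 6-{2-[(tert-butyldimethylsilyl)oxy]-2-[4-(methoxymethoxy)phenyl]ethyl}-3-diazo-2H-pyran-2,4(3H)-dione F6.
   - Cyclopropanation of 10 as in step 6 gives the spirocyclopropane carrying the masked styryl side chain F7.
   - Carbonate methanolysis as in step 7 gives the corresponding (2S,3S)-dihydrofuran catechol F8.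
   - HCl in MeOH then removes both MOM groups and ionises the para-hydroxybenzylic silyl ether, which eliminates to the E-styryl group.

   The fallback comes back to the route at 23.

**Further compounds**

F1 | step 7 | 4-{(2S,3S)-3-[4-(methoxymethoxy)-2-oxo-2H-pyran-6-yl]-6-methyl-4-oxo-2,3-dihydro-4H-furo[3,2-c]pyran-2-yl}-1,2-phenylene diacetate | O=c1cc(OCOC)cc([C@H]2c3c(cc(C)oc3=O)O[C@@H]2c2ccc(OC(C)=O)c(OC(C)=O)c2)o1
F2 | step 6 | 6-methyl-2-oxo-3-(phenyliodonio)-2H-pyran-4-olate | CC1=CC([O-])=C([I+]c2ccccc2)C(=O)O1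
F3 | step 6 | racemic trans-spirocyclopropane (12 and its enantiomer, 1:1) | O=c1cc(OCOC)cc([C@@H]2[C@@H](c3ccc(OC(C)=O)c(OC(C)=O)c3)[C@]24C(=O)C=C(C)OC4=O)o1.O=c1cc(OCOC)cc([C@H]2[C@H](c3ccc(OC(C)=O)c(OC(C)=O)c3)[C@@]24C(=O)C=C(C)OC4=O)o1
F4 | step 10 | 4-hydroxy-6-{2-hydroxy-2-[4-(methoxymethoxy)phenyl]ethyl}-2H-pyran-2-one (racemic) | O=c1cc(O)cc(CC(O)c2ccc(OCOC)cc2)o1
F5 | step 10 | 6-{2-[(tert-butyldimethylsilyl)oxy]-2-[4-(methoxymethoxy)phenyl]ethyl}-4-hydroxy-2H-pyran-2-one (racemic) | O=c1cc(O)cc(CC(O[Si](C)(C)C(C)(C)C)c2ccc(OCOC)cc2)o1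
F6 | step 10 | 6-{2-[(tert-butyldimethylsilyl)oxy]-2-[4-(methoxymethoxy)phenyl]ethyl}-3-diazo-2H-pyran-2,4(3H)-dione (racemic) | [N-]=[N+]=C1C(=O)C=C(CC(O[Si](C)(C)C(C)(C)C)c2ccc(OCOC)cc2)OC1=O
F7 | step 10 | 4-{(1S,2R,3R)-6-{2-[(tert-butyldimethylsilyl)oxy]-2-[4-(methoxymethoxy)phenyl]ethyl}-2-[4-(methoxymethoxy)-2-oxo-2H-pyran-6-yl]-4,8-dioxo-5-oxaspiro[2.5]oct-6-en-1-yl}-1,2-phenylene diacetate (both epimers at the silyloxy carbon) | O=c1cc(OCOC)cc([C@@H]2[C@@H](c3ccc(OC(C)=O)c(OC(C)=O)c3)[C@]24C(=O)C=C(CC(O[Si](C)(C)C(C)(C)C)c3ccc(OCOC)cc3)OC4=O)o1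
F8 | step 10 | (2S,3S)-6-{2-[(tert-butyldimethylsilyl)oxy]-2-[4-(methoxymethoxy)phenyl]ethyl}-2-(3,4-dihydroxyphenyl)-3-[4-(methoxymethoxy)-2-oxo-2H-pyran-6-yl]-2,3-dihydro-4H-furo[3,2-c]pyran-4-one (both epimers at the silyloxy carbon) | O=c1cc(OCOC)cc([C@H]2c3c(cc(CC(O[Si](C)(C)C(C)(C)C)c4ccc(OCOC)cc4)oc3=O)O[C@@H]2c2ccc(O)c(O)c2)o1
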